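**Retrosynthetic overview**

- Ring numbering: C1 = CH(OH) next to C2 (heptenyl), C3 (CH2OH), C4 = CH(OH), C5/C6 = oxirane, C6 carrying the side chain. With the C5–C6 oxirane read as a masked C5=C6 alkene, the carbocycle is a cyclohexa-2,5-diene-1,4-diol: both carbinol carbons (C1, C4) sit between two ring sp2 carbons, so the ring is two β-formylvinyl units (C1–C2=C3 and C4–C5=C6) joined head to tail.
- Key disconnection: C3–C4 and C6–C1, made together in a copper-catalysed alkenyl-transfer/Brook-relay [3+3] annulation of a (Z)-β-silyl enal (C1–C3) with a (Z)-β-boryl enal (C4–C6 plus side chain); the silyl shift leaves O1 protected and O4 free.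
- Fragments: the silyl enal from (E)-2,3-dibromobut-2-ene-1,4-diol (Suzuki–Miyaura coupling, silylation, retro-Brook shift, oxidation); the boryl enal from propargyl alcohol and a bromo enoate (alkyne allylation, oxidation, hydroiodination, Miyaura borylation).
- Stereochemical relay: C1 from the chiral copper catalyst; C5/C6 by epoxidation anti to the silyloxy groups; C4 by oxidation and hydride delivery anti to the oxirane, the same reduction giving the CH2OH group.
- Ring order: carbocycle (key step), then oxirane; ester hydrolysis and desilylation last.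

Key step: step 9

Remark: ethyl (2E)-4-bromo-2-methylbut-2-enoate is taken as a purchasable building block, and the ligand antipode named in the key step is assigned by analogy as the one that gives the (1S) carbinol.

**Route**

Step 1
Reactants: 1 (2E)-2,3-dibromobut-2-ene-1,4-diol; 2 [(1E)-hept-1-enyl]boronic acid
Product: 3 (2Z)-2-bromo-3-[(1E)-hept-1-enyl]but-2-ene-1,4-diol
Conditions: Pd(PPh3)4 (5 mol %), Na2CO3 (2 M aq), THF, 55 °C, 1 in threefold excess
Reagents that add atoms: none
Why: Suzuki–Miyaura coupling at one C–Br bond of the symmetric (E)-dibromide (excess 1 favours mono-coupling) with retention at both partners, which should leave the remaining bromine cis to one CH2OH and the heptenyl group cis to the other.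

Step 2
Reactants: 3 (2Z)-2-bromo-3-[(1E)-hept-1-enyl]but-2-ene-1,4-diol
Product: 4 (2Z)-2-bromo-3-[(1E)-hept-1-enyl]-1,4-bis(triethylsilyloxy)but-2-ene
Conditions: Et3SiCl, imidazole, CH2Cl2, 0 °C
Reagents that add atoms: chlorotriethylsilane, CC[Si](Cl)(CC)CC
Why: Standard silylation of both primary alcohols; the silyl ether cis to bromine is the one used in the next step.

Step 3
Reactants: 4 (2Z)-2-bromo-3-[(1E)-hept-1-enyl]-1,4-bis(triethylsilyloxy)but-2-ene
Product: 6 (2Z)-2-[(1E)-hept-1-enyl]-3-(triethylsilyl)-4-(triethylsilyloxy)but-2-en-1-ol, via alkenyllithium 5 (not isolated)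
Conditions: t-BuLi (2.1 equiv), THF, −78 °C to 0 °C; H2O
Reagents that add atoms: none
Why: Bromine–lithium exchange should give the configurationally stable alkenyllithium, which takes the silyl group from the cis γ-oxygen through a five-membered transition state (retro-1,4-Brook rearrangement, favoured over the strained 1,3-shift from the geminal CH2O–Si), installing the C-silyl group with retention and freeing only the alcohol that becomes C1.

Step 4
Reactants: 6 (2Z)-2-[(1E)-hept-1-enyl]-3-(triethylsilyl)-4-(triethylsilyloxy)but-2-en-1-ol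
Product: 7 (2Z)-2-[(1E)-hept-1-enyl]-3-(triethylsilyl)-4-(triethylsilyloxy)but-2-enal
Conditions: Dess–Martin periodinane, NaHCO3, CH2Cl2, 0 °C
Reagents that add atoms: none
Why: Dess–Martin oxidation of the allylic alcohol to the enal under buffered, non-isomerising conditions, keeping silicon cis to the formyl group.

Step 5
Reactants: 8 prop-2-yn-1-ol; 9 ethyl (2E)-4-bromo-2-methylbut-2-enoate
Product: 10 ethyl (2E)-7-hydroxy-2-methylhept-2-en-5-ynoate
Conditions: CuI (10 mol %), K2CO3, n-Bu4NCl, DMF, rt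
Reagents that add atoms: none
Why: Copper-catalysed coupling of the terminal alkyne (as its copper acetylide) with the primary allylic bromide by direct substitution should give the skipped enyne without touching the (E)-enoate.

Step 6
Reactants: 10 ethyl (2E)-7-hydroxy-2-methylhept-2-en-5-ynoate
Product: 11 ethyl (2E)-2-methyl-7-oxohept-2-en-5-ynoate
Conditions: Dess–Martin periodinane, NaHCO3, CH2Cl2, 0 °C
Reagents that add atoms: none
Why: Dess–Martin oxidation of the propargylic alcohol to the ynal, to be used at once because its doubly activated CH2 makes it prone to isomerisation.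

Step 7
Reactants: 11 ethyl (2E)-2-methyl-7-oxohept-2-en-5-ynoate
Product: 12 ethyl (2E,5Z)-5-iodo-2-methyl-7-oxohepta-2,5-dienoate
Conditions: NaI, AcOH, rt
Reagents that add atoms: sodium iodide, [Na+].[I-]
Why: Anti hydroiodination of the ynal (conjugate addition of iodide, then protonation) should give the (Z)-β-iodo enal with iodine cis to the formyl group.

Step 8
Reactants: 12 ethyl (2E,5Z)-5-iodo-2-methyl-7-oxohepta-2,5-dienoate
Product: 13 ethyl (2E,5E)-2-methyl-7-oxo-5-(4,4,5,5-tetramethyl-1,3,2-dioxaborolan-2-yl)hepta-2,5-dienoate (boron cis to CHO)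
Conditions: B2pin2, PdCl2(PPh3)2 (3 mol %), PPh3, KOPh, toluene, 50 °C
Reagents that add atoms: bis(pinacolato)diboron, CC1(C)OB(OC1(C)C)B1OC(C)(C)C(C)(C)O1
Why: Miyaura borylation of the alkenyl iodide with retention of geometry, the weak base potassium phenoxide sparing the aldehyde.

Step 9
Reactants: 7 (2Z)-2-[(1E)-hept-1-enyl]-3-(triethylsilyl)-4-(triethylsilyloxy)but-2-enal; 13 ethyl (2E,5E)-2-methyl-7-oxo-5-(4,4,5,5-tetramethyl-1,3,2-dioxaborolan-2-yl)hepta-2,5-dienoate
Product: 15 ethyl (2E)-4-[(1S,4R)-2-[(1E)-hept-1-enyl]-4-hydroxy-1-(triethylsilyloxy)-3-(triethylsilyloxymethyl)cyclohexa-2,5-dien-6-yl]-2-methylbut-2-enoate, via cyclised borate 14 (not isolated)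
Conditions: CuF(PPh3)3·2MeOH (10 mol %), (R)-DTBM-SEGPHOS (12 mol %), THF/DMF, 40 °C, 13 added over 8 h to 7 (1.3 equiv); aq NH4Cl
Reagents that add atoms: none
Why: Proposed new method: the fluoride- or alkoxide-bound monovalent copper should take the alkenyl group from boron of 13, the chiral alkenylcopper adds 1,2 to the formyl group of 7 (C6–C1), the resulting copper alkoxide passes the cis triethylsilyl group from C3 to O1 by a 1,4-Brook shift, and the new C3 alkenylcopper adds to the formyl group of the other half (C3–C4), after which the C4 copper alkoxide is exchanged by the next boronate. The closest known reaction types are the copper fluoride/bisphosphine-catalysed enantioselective 1,2-addition of alkenylboronates to aldehydes and the copper-alkoxide-induced 1,4 carbon-to-oxygen silyl migration of (Z)-γ-silyl allylic alcohols used in anion relay chemistry, merged here into a head-to-tail [3+3] annulation. The carbocycle closes by a 6-exo-trig addition of the C3 alkenylcopper to the C4 aldehyde. C1 is set by the ligand in the intermolecular addition; C4 is set in the ring closure and is expected cis to O1 (same facial sense of the same chiral alkenylcopper, both oxygens pseudo-equatorial in the boat-like closure), but it is reset in steps 14 and 15. The step needs cross- over self-addition, secured because only 13 carries a transferable boron group and only 7 can relay, and helped by slow addition of 13 to excess 7; the low boronate concentration also lets the intramolecular silyl shift outrun boron-for-copper exchange at O1. Conjugate addition is blocked because both enal β-carbons are fully substituted, and the silyl shift leaves O1 protected and O4 free.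

Step 10
Reactants: 15 ethyl (2E)-4-[(1S,4R)-2-[(1E)-hept-1-enyl]-4-hydroxy-1-(triethylsilyloxy)-3-(triethylsilyloxymethyl)cyclohexa-2,5-dien-6-yl]-2-methylbut-2-enoate
Product: 16 ethyl (2E)-4-[(1S,4R)-2-[(1E)-hept-1-enyl]-1,4-bis(triethylsilyloxy)-3-(triethylsilyloxymethyl)cyclohexa-2,5-dien-6-yl]-2-methylbut-2-enoate
Conditions: Et3SiCl, imidazole, DMF, 0 °C
Reagents that add atoms: chlorotriethylsilane, CC[Si](Cl)(CC)CC
Why: Silylation of the free C4 hydroxyl so that it is masked in the Swern step and cannot direct the later epoxidation to its own face.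

Step 11
Reactants: 16 ethyl (2E)-4-[(1S,4R)-2-[(1E)-hept-1-enyl]-1,4-bis(triethylsilyloxy)-3-(triethylsilyloxymethyl)cyclohexa-2,5-dien-6-yl]-2-methylbut-2-enoate
Product: 17 ethyl (2E)-4-[(1S,4R)-3-formyl-2-[(1E)-hept-1-enyl]-1,4-bis(triethylsilyloxy)cyclohexa-2,5-dien-6-yl]-2-methylbut-2-enoate
Conditions: (COCl)2, DMSO, CH2Cl2, −78 °C to −40 °C; Et3N
Reagents that add atoms: none
Why: Swern conditions should cleave and oxidise the primary allylic triethylsilyl ether selectively (oxidative desilylation, secondary triethylsilyl ethers being inert), giving the C3 enal that deactivates the C2=C3 diene towards peracid.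

Step 12
Reactants: 17 ethyl (2E)-4-[(1S,4R)-3-formyl-2-[(1E)-hept-1-enyl]-1,4-bis(triethylsilyloxy)cyclohexa-2,5-dien-6-yl]-2-methylbut-2-enoate
Product: 18 ethyl (2E)-4-[(1R,4S,5R,6R)-5,6-epoxy-3-formyl-2-[(1E)-hept-1-enyl]-1,4-bis(triethylsilyloxy)cyclohex-2-en-6-yl]-2-methylbut-2-enoate
Conditions: mCPBA, NaHCO3, CH2Cl2, 0 °C
Reagents that add atoms: 3-chloroperoxybenzoic acid, OOC(=O)c1cccc(Cl)c1
Why: Prilezhaev epoxidation of the only electron-rich alkene left (C5=C6) from the face opposite to the two cis allylic silyloxy groups, which should set C5 and C6 with the oxirane trans to O1.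

Step 13
Reactants: 18 ethyl (2E)-4-[(1R,4S,5R,6R)-5,6-epoxy-3-formyl-2-[(1E)-hept-1-enyl]-1,4-bis(triethylsilyloxy)cyclohex-2-en-6-yl]-2-methylbut-2-enoate
Product: 19 ethyl (2E)-4-[(1R,4S,5R,6R)-5,6-epoxy-3-formyl-2-[(1E)-hept-1-enyl]-4-hydroxy-1-(triethylsilyloxy)cyclohex-2-en-6-yl]-2-methylbut-2-enoate
Conditions: HF·pyridine, pyridine, THF, −20 °C to 0 °C
Reagents that add atoms: none
Why: Fluoride should cleave the less hindered C4 silyl ether (next to the oxirane CH) faster than the C1 silyl ether (between the quaternary oxirane carbon and the dienyl-bearing C2), under acidic conditions that exclude epoxide migration.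

Step 14
Reactants: 19 ethyl (2E)-4-[(1R,4S,5R,6R)-5,6-epoxy-3-formyl-2-[(1E)-hept-1-enyl]-4-hydroxy-1-(triethylsilyloxy)cyclohex-2-en-6-yl]-2-methylbut-2-enoate
Product: 20 ethyl (2E)-4-[(1R,5S,6R)-5,6-epoxy-3-formyl-2-[(1E)-hept-1-enyl]-4-oxo-1-(triethylsilyloxy)cyclohex-2-en-6-yl]-2-methylbut-2-enoate
Conditions: Dess–Martin periodinane, NaHCO3, CH2Cl2, 0 °C
Reagents that add atoms: none
Why: Dess–Martin oxidation of the C4 alcohol erases its configuration and gives the epoxy ene-dicarbonyl compound, to be reduced without purification.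

Step 15
Reactants: 20 ethyl (2E)-4-[(1R,5S,6R)-5,6-epoxy-3-formyl-2-[(1E)-hept-1-enyl]-4-oxo-1-(triethylsilyloxy)cyclohex-2-en-6-yl]-2-methylbut-2-enoate
Product: 21 ethyl (2E)-4-[(1R,4R,5R,6R)-5,6-epoxy-2-[(1E)-hept-1-enyl]-4-hydroxy-3-(hydroxymethyl)-1-(triethylsilyloxy)cyclohex-2-en-6-yl]-2-methylbut-2-enoate
Conditions: NaBH4, CeCl3·7H2O, MeOH, −78 °C
Reagents that add atoms: none
Why: Luche reduction should reduce the C4 ketone and the C3 aldehyde in 1,2-fashion, hydride attacking C4 anti to the oxirane oxygen so that the C4 hydroxyl ends cis to the oxirane.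

Step 16
Reactants: 21 ethyl (2E)-4-[(1R,4R,5R,6R)-5,6-epoxy-2-[(1E)-hept-1-enyl]-4-hydroxy-3-(hydroxymethyl)-1-(triethylsilyloxy)cyclohex-2-en-6-yl]-2-methylbut-2-enoate
Product: 22 (2E)-4-[(1R,4R,5R,6R)-5,6-epoxy-2-[(1E)-hept-1-enyl]-4-hydroxy-3-(hydroxymethyl)-1-(triethylsilyloxy)cyclohex-2-en-6-yl]-2-methylbut-2-enoic acid
Conditions: LiOH, THF/MeOH/H2O, 0 °C; then 0.5 M HCl to pH 4
Reagents that add atoms: lithium hydroxide, [Li+].[OH-]
Why: Saponification of the ethyl ester while O1 is still silylated, so that no alkoxide trans to the oxirane can start a Payne rearrangement (the free C4 hydroxyl is cis and cannot).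

Step 17
Reactants: 22 (2E)-4-[(1R,4R,5R,6R)-5,6-epoxy-2-[(1E)-hept-1-enyl]-4-hydroxy-3-(hydroxymethyl)-1-(triethylsilyloxy)cyclohex-2-en-6-yl]-2-methylbut-2-enoic acid
Product: 23 (2E)-4-[(1R,4R,5R,6S)-5,6-epoxy-2-[(1E)-hept-1-enyl]-1,4-dihydroxy-3-(hydroxymethyl)cyclohex-2-en-6-yl]-2-methylbut-2-enoic acid
Conditions: HF·pyridine, pyridine, THF, 0 °C to rt
Reagents that add atoms: none
Why: Buffered fluoride desilylation under non-basic conditions should release the C1 hydroxyl without epoxide migration and give the target.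

**Compound list**

1 | (2E)-2,3-dibromobut-2-ene-1,4-diol | OC/C(Br)=C(\Br)CO | starting material
2 | [(1E)-hept-1-enyl]boronic acid | CCCCC/C=C/B(O)O | starting material
3 | (2Z)-2-bromo-3-[(1E)-hept-1-enyl]but-2-ene-1,4-diol | OC/C(Br)=C(/CO)\C=C\CCCCC | intermediate
4 | (2Z)-2-bromo-3-[(1E)-hept-1-enyl]-1,4-bis(triethylsilyloxy)but-2-ene | CC[Si](CC)(CC)OC/C(Br)=C(/CO[Si](CC)(CC)CC)\C=C\CCCCC | intermediate
5 | alkenyllithium from 4 (lithium in place of bromine, cis to the silyloxymethyl group on the neighbouring alkene carbon) | CC[Si](CC)(CC)OC/C([Li])=C(/CO[Si](CC)(CC)CC)\C=C\CCCCC | intermediate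
6 | (2Z)-2-[(1E)-hept-1-enyl]-3-(triethylsilyl)-4-(triethylsilyloxy)but-2-en-1-ol | CC[Si](CC)(CC)OC/C([Si](CC)(CC)CC)=C(/CO)\C=C\CCCCC | intermediate
7 | (2Z)-2-[(1E)-hept-1-enyl]-3-(triethylsilyl)-4-(triethylsilyloxy)but-2-enal (silicon cis to CHO) | CC[Si](CC)(CC)OC/C([Si](CC)(CC)CC)=C(/C=O)\C=C\CCCCC | intermediate
8 | prop-2-yn-1-ol | OCC#C | starting material
9 | ethyl (2E)-4-bromo-2-methylbut-2-enoate | BrC/C=C(\C)C(=O)OCC | starting material
10 | ethyl (2E)-7-hydroxy-2-methylhept-2-en-5-ynoate | OCC#CC/C=C(\C)C(=O)OCC | intermediate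
11 | ethyl (2E)-2-methyl-7-oxohept-2-en-5-ynoate | O=CC#CC/C=C(\C)C(=O)OCC | intermediate
12 | ethyl (2E,5Z)-5-iodo-2-methyl-7-oxohepta-2,5-dienoate | O=C/C=C(\I)C/C=C(\C)C(=O)OCC | intermediate
13 | ethyl (2E,5E)-2-methyl-7-oxo-5-(4,4,5,5-tetramethyl-1,3,2-dioxaborolan-2-yl)hepta-2,5-dienoate (boron cis to CHO) | O=C/C=C(\B1OC(C)(C)C(C)(C)O1)C/C=C(\C)C(=O)OCC | intermediate
14 | O4-pinacolboryl ether of 15 (cyclised borate) | CCCCC/C=C/C1=C(CO[Si](CC)(CC)CC)[C@H](OB2OC(C)(C)C(C)(C)O2)C=C(C/C=C(\C)C(=O)OCC)[C@@H]1O[Si](CC)(CC)CC | intermediate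
15 | ethyl (2E)-4-[(1S,4R)-2-[(1E)-hept-1-enyl]-4-hydroxy-1-(triethylsilyloxy)-3-(triethylsilyloxymethyl)cyclohexa-2,5-dien-6-yl]-2-methylbut-2-enoate (overview numbering; O1 and O4 cis) | CCCCC/C=C/C1=C(CO[Si](CC)(CC)CC)[C@H](O)C=C(C/C=C(\C)C(=O)OCC)[C@@H]1O[Si](CC)(CC)CC | intermediate
16 | (1S,4R) tris(triethylsilyl) ether of the dienediol (O4-silyl ether of 15) | CCCCC/C=C/C1=C(CO[Si](CC)(CC)CC)[C@H](O[Si](CC)(CC)CC)C=C(C/C=C(\C)C(=O)OCC)[C@@H]1O[Si](CC)(CC)CC | intermediate
17 | ethyl (2E)-4-[(1S,4R)-3-formyl-2-[(1E)-hept-1-enyl]-1,4-bis(triethylsilyloxy)cyclohexa-2,5-dien-6-yl]-2-methylbut-2-enoate | CCCCC/C=C/C1=C(C=O)[C@H](O[Si](CC)(CC)CC)C=C(C/C=C(\C)C(=O)OCC)[C@@H]1O[Si](CC)(CC)CC | intermediate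
18 | ethyl (2E)-4-[(1R,4S,5R,6R)-5,6-epoxy-3-formyl-2-[(1E)-hept-1-enyl]-1,4-bis(triethylsilyloxy)cyclohex-2-en-6-yl]-2-methylbut-2-enoate (oxirane trans to both silyloxy groups) | CCCCC/C=C/C1=C(C=O)[C@H](O[Si](CC)(CC)CC)[C@H]2O[C@@]2(C/C=C(\C)C(=O)OCC)[C@@H]1O[Si](CC)(CC)CC | intermediate
19 | ethyl (2E)-4-[(1R,4S,5R,6R)-5,6-epoxy-3-formyl-2-[(1E)-hept-1-enyl]-4-hydroxy-1-(triethylsilyloxy)cyclohex-2-en-6-yl]-2-methylbut-2-enoate | CCCCC/C=C/C1=C(C=O)[C@H](O)[C@H]2O[C@@]2(C/C=C(\C)C(=O)OCC)[C@@H]1O[Si](CC)(CC)CC | intermediate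
20 | ethyl (2E)-4-[(1R,5S,6R)-5,6-epoxy-3-formyl-2-[(1E)-hept-1-enyl]-4-oxo-1-(triethylsilyloxy)cyclohex-2-en-6-yl]-2-methylbut-2-enoate | CCCCC/C=C/C1=C(C=O)C(=O)[C@H]2O[C@@]2(C/C=C(\C)C(=O)OCC)[C@@H]1O[Si](CC)(CC)CC | intermediate
21 | ethyl (2E)-4-[(1R,4R,5R,6R)-5,6-epoxy-2-[(1E)-hept-1-enyl]-4-hydroxy-3-(hydroxymethyl)-1-(triethylsilyloxy)cyclohex-2-en-6-yl]-2-methylbut-2-enoate (4-OH cis to oxirane) | CCCCC/C=C/C1=C(CO)[C@@H](O)[C@H]2O[C@@]2(C/C=C(\C)C(=O)OCC)[C@@H]1O[Si](CC)(CC)CC | intermediate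
22 | (2E)-4-[(1R,4R,5R,6R)-5,6-epoxy-2-[(1E)-hept-1-enyl]-4-hydroxy-3-(hydroxymethyl)-1-(triethylsilyloxy)cyclohex-2-en-6-yl]-2-methylbut-2-enoic acid | CCCCC/C=C/C1=C(CO)[C@@H](O)[C@H]2O[C@@]2(C/C=C(\C)C(=O)O)[C@@H]1O[Si](CC)(CC)CC | intermediate
23 | (2E)-4-[(1R,4R,5R,6S)-5,6-epoxy-2-[(1E)-hept-1-enyl]-1,4-dihydroxy-3-(hydroxymethyl)cyclohex-2-en-6-yl]-2-methylbut-2-enoic acid | CCCCC/C=C/C1=C(CO)[C@@H](O)[C@H]2O[C@@]2(C/C=C(\C)C(=O)O)[C@@H]1O | target

**Step count and risks**

Total steps: 17. Longest linear sequence: 13 steps (steps 1–4 then 9–17; the branch through steps 5–8 is equally long).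

The three steps most likely to fail:

First, step 9 (proposed new method). The relay may stall at the open-chain adduct if boron-for-copper exchange at O1 outruns the silyl shift; 13 may add to itself; facial control in the first addition may be weak; and formation of the C4 epimer would erode the facial bias of step 12. The fallback uses known reactions only, sets out from 12 and 7 and returns at 15. The aldehyde of 12 is masked with 1,2-bis(trimethylsilyloxy)ethane and TMSOTf to give the dioxolane acetal F1. A Nozaki–Hiyama–Kishi coupling of F1 with 7 (CrCl2, NiCl2 cat., chiral sulfonamide ligand, or racemic with lipase resolution) forms C6–C1 and should give the open-chain carbinol F2. CuOtBu in THF/DMF induces the 1,4 carbon-to-oxygen silyl shift and iodine traps the alkenylcopper, giving the iodo silyl ether F3. Mild aqueous acid removes the acetal to give the iodo aldehyde F4, and an intramolecular Nozaki–Hiyama–Kishi reaction (CrCl2, NiCl2 cat., high dilution) closes C3–C4 to 15.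

Second, step 13. Both secondary silyl ethers may be lost, or cleavage may occur at the wrong oxygen. The fallback replaces steric discrimination by an orthogonal group; it sets out from 15 and returns at 19. Compound 15 is acylated with chloroacetic anhydride and pyridine to the chloroacetate F5; Swern oxidative desilylation gives the enal chloroacetate F6; mCPBA gives the epoxy chloroacetate F7; thiourea with NaHCO3 in ethanol removes the chloroacetyl group without base-induced epoxide migration and gives 19.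

Third, step 14. The strongly electrophilic ene-dicarbonyl compound may decompose (hydration, conjugate addition, oxirane opening), and hydride delivery to it may lack facial control. The fallback inverts C4 by substitution instead of oxidation and reduction; it sets out from 19 and returns at 21. A Mitsunobu reaction of 19 (4-nitrobenzoic acid, PPh3, DIAD) should give the inverted 4-nitrobenzoate F8; methanolysis (K2CO3, MeOH, 0 °C) gives the C4-epimeric alcohol F9, whose hydroxyl is cis to the oxirane and cannot undergo Payne rearrangement; Luche reduction of the aldehyde alone then gives 21.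

Further compounds
F1 | step 9 | ethyl (2E,5Z)-6-(1,3-dioxolan-2-yl)-5-iodo-2-methylhexa-2,5-dienoate | O1CCOC1/C=C(\I)C/C=C(\C)C(=O)OCC
F2 | step 9 | open-chain (S)-carbinol from 7 and F1 (C6–C1 formed; silicon cis to the carbinol, dioxolane cis to the carbinol) | CC[Si](CC)(CC)OC/C([Si](CC)(CC)CC)=C(\C=C\CCCCC)[C@@H](O)/C(=C\C1OCCO1)C/C=C(\C)C(=O)OCC
F3 | step 9 | alkenyl iodide O-triethylsilyl ether from F2 (iodine in place of the C-silyl group) | CC[Si](CC)(CC)OC/C(I)=C(\C=C\CCCCC)[C@@H](O[Si](CC)(CC)CC)/C(=C\C1OCCO1)C/C=C(\C)C(=O)OCC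
F4 | step 9 | iodo aldehyde from F3 (acetal removed) | CC[Si](CC)(CC)OC/C(I)=C(\C=C\CCCCC)[C@@H](O[Si](CC)(CC)CC)/C(=C\C=O)C/C=C(\C)C(=O)OCC
F5 | step 13 | O4-chloroacetate of 15 | CCCCC/C=C/C1=C(CO[Si](CC)(CC)CC)[C@H](OC(=O)CCl)C=C(C/C=C(\C)C(=O)OCC)[C@@H]1O[Si](CC)(CC)CC
F6 | step 13 | 3-formyl dienyl chloroacetate from F5 | CCCCC/C=C/C1=C(C=O)[C@H](OC(=O)CCl)C=C(C/C=C(\C)C(=O)OCC)[C@@H]1O[Si](CC)(CC)CC
F7 | step 13 | 5,6-epoxide of F6 (oxirane trans to both oxygen substituents) | CCCCC/C=C/C1=C(C=O)[C@H](OC(=O)CCl)[C@H]2O[C@@]2(C/C=C(\C)C(=O)OCC)[C@@H]1O[Si](CC)(CC)CC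
F8 | step 14 | C4-inverted 4-nitrobenzoate of 19 | CCCCC/C=C/C1=C(C=O)[C@@H](OC(=O)c3ccc(cc3)[N+]([O-])=O)[C@H]2O[C@@]2(C/C=C(\C)C(=O)OCC)[C@@H]1O[Si](CC)(CC)CC
F9 | step 14 | C4 epimer of 19 (4-OH cis to oxirane) | CCCCC/C=C/C1=C(C=O)[C@@H](O)[C@H]2O[C@@]2(C/C=C(\C)C(=O)OCC)[C@@H]1O[Si](CC)(CC)CC
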